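**Retrosynthetic overview**
1. The coumarate is attached last to labda‑13(16),14‑diene‑7α,8α,19‑triol 25. Its 7α,8α‑diol with the C8 methyl is traced back to an 8α,17‑epoxy‑7α‑ol and then to an exocyclic 8(17)‑alkene.
2. The side‑chain diene comes from a C14 aldehyde (methylenation, then Wittig) that is carried as a radical‑inert dioxolane.
3. Key disconnection: the C4–C5 and C9–C10 bonds. An acyclic (E,E)‑diene α‑methyl β‑keto ester is folded by Mn(OAc)3/Cu(OAc)2 oxidative radical bicyclization; ring A closes first and ring B last, and the step ends as the 8(17)‑alkene.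
4. Enabling feature: C4 (quaternary, bearing the carboxyl‑level C19), C10 and C8 each carry a methyl group and are 1,5‑related. C4 can therefore be a β‑dicarbonyl radical site, and the trisubstituted alkenes C5=C10 and C8=C9 sit correctly for two 6‑endo closures into rings A and B.
5. The C3 ketone is a temporary activating group and the (−)‑8‑phenylmenthyl ester is both chiral auxiliary and latent C19. The precursor is assembled from geranyl bromide, 2‑(2‑bromoethyl)‑1,3‑dioxolane and ethyl 2‑methylacetoacetate.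

Key step: step 6

Remark (convention): labdane numbering is used for all bicyclic compounds (decalin C1–C10, side chain C11–C16, C17 on C8, C18 α and C19 β on C4, C20 on C10); "8‑phenylmenthyl" means (1R,2S,5R)‑5‑methyl‑2‑(2‑phenylpropan‑2‑yl)cyclohexyl, except in the step 6 fallback, where "(+)‑8‑phenylmenthyl" is the (1S,2R,5S) group.
Remark (assumption): the (−)‑8‑phenylmenthyl ester is taken to direct the cyclization of 11 to the 4β‑carboxyl/10β‑methyl (podocarpic‑acid‑type) series; if the opposite sense is found, (+)‑8‑phenylmenthol is used and nothing else changes.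

**Step 1**
Reactants: 1 geranyl bromide; 2 2‑(2‑bromoethyl)‑1,3‑dioxolane
Product: 4 2‑[(4E)‑5,9‑dimethyldeca‑4,8‑dien‑1‑yl]‑1,3‑dioxolane, via Grignard reagent 3 (not isolated)
Conditions: 2, Mg, THF, 30 °C; then 1, Li2CuCl4 (2 mol%), THF, −10 °C → rt
Reagents that add atoms: none
Why: Copper‑catalysed (Kochi‑type) coupling of a primary allylic bromide with a primary alkyl Grignard reagent should proceed by SN2 displacement with retention of the (E)‑alkene; no stereocentre is formed.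

**Step 2**
Reactants: 4
Product: 5 (2E,6E)‑10‑(1,3‑dioxolan‑2‑yl)‑2,6‑dimethyldeca‑2,6‑dien‑1‑ol
Conditions: SeO2 (0.3 equiv), t‑BuOOH (3 equiv), salicylic acid (0.1 equiv), CH2Cl2, 0 °C → rt
Reagents that add atoms: selenium dioxide, O=[Se]=O (oxygen carrier); tert‑butyl hydroperoxide, CC(C)(C)OO
Why: The SeO2/t‑BuOOH allylic oxidation (ene reaction, then [2,3]‑sigmatropic shift) should select the (E)‑methyl group of the terminal trisubstituted alkene and keep the E geometry.

**Step 3**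
Reactants: 5
Product: 6 2‑[(4E,8E)‑10‑bromo‑5,9‑dimethyldeca‑4,8‑dien‑1‑yl]‑1,3‑dioxolane
Conditions: CBr4, PPh3, CH2Cl2, −20 → 0 °C
Reagents that add atoms: carbon tetrabromide, BrC(Br)(Br)Br
Why: The Appel reaction should convert the primary allylic alcohol to the bromide under neutral conditions, without allylic transposition or loss of the acetal.

**Step 4**
Reactants: 7 (−)‑8‑phenylmenthol; 8 ethyl 2‑methyl‑3‑oxobutanoate
Product: 9 8‑phenylmenthyl 2‑methyl‑3‑oxobutanoate (epimers at C2)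
Conditions: DMAP (0.3 equiv), toluene, reflux, removal of EtOH
Reagents that add atoms: none
Why: DMAP‑catalysed transesterification of a β‑keto ester (through the acylketene) attaches the auxiliary; the epimerisable α‑centre is irrelevant because it later becomes a radical.

**Step 5**
Reactants: 9; 6
Product: 11 8‑phenylmenthyl (6E,10E)‑14‑(1,3‑dioxolan‑2‑yl)‑2,6,10‑trimethyl‑3‑oxotetradeca‑6,10‑dienoate (epimers at C2), via dilithium dianion 10 (not isolated)
Conditions: LDA (2.1 equiv), THF, 0 °C; then 6, 0 °C; aq. NH4Cl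
Reagents that add atoms: none
Why: Weiler dianion alkylation should occur only at the more basic terminal (γ) carbanion, forming the C1–C2 bond and leaving both alkene geometries untouched.

**Step 6**
Reactants: 11
Product: 15 8‑phenylmenthyl 14,14‑(ethylenedioxy)‑3‑oxo‑15,16‑dinorlabd‑8(17)‑en‑19‑oate (5α‑H, 9α‑H, 10β‑Me, 4α‑Me, 4β‑ester), via C4 radical 12 (not isolated), via monocyclic C10 radical 13 (not isolated), via bicyclic C8 radical 14 (not isolated)
Conditions: Mn(OAc)3·2H2O (2.2 equiv), Cu(OAc)2·H2O (1.0 equiv), KOAc (2 equiv), degassed AcOH, 25 °C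
Reagents that add atoms: none
Why: Mn(OAc)3 oxidises the enolised β‑keto ester to the electrophilic C4 radical 12, which adds 6‑endo‑trig to C5 of the C5=C10 alkene (ring A, radical 13); the tertiary C10 radical then adds 6‑endo‑trig to C9 of the C8=C9 alkene (ring B, radical 14), and Cu(OAc)2 oxidises the tertiary C8 radical with loss of a C17 hydrogen to the exocyclic alkene. The closest known reaction type is the oxidative free‑radical polyene cyclization of α‑methyl β‑keto esters with manganese triacetate and copper diacetate, including its 8‑phenylmenthyl ester variant used for the podocarpic acid ring system. Both closures should pass through chair‑like transition states of the (E,E)‑diene, so that C5–H and the C10 methyl become trans, C9–H becomes α with the side chain equatorial, and at C4 the ester becomes axial (β) and the methyl equatorial, as in the precedent. The absolute sense is set at the first C4–C5 bond formation by the auxiliary, whose phenyl group shields one face of the planar keto ester radical. The step needs 6‑endo over 5‑exo closure, which the methyl groups on C10 and C8 secure by blocking the internal alkene carbons; it needs ring B closure of 13 to be faster than its oxidation by copper, as in the known bi‑ to tetracyclizations; and it needs a side chain without radical acceptors, which the saturated acetal chain provides.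

**Step 7**
Reactants: 15
Product: 16 C3 tosylhydrazone of 15
Conditions: TsNHNH2 (1.5 equiv), EtOH, 70 °C
Reagents that add atoms: p‑toluenesulfonohydrazide, Cc1ccc(cc1)S(=O)(=O)NN
Why: Condensation of the only ketone with tosylhydrazide in neutral ethanol should leave the acetal, the ester and the alkene untouched.

**Step 8**
Reactants: 16
Product: 19 8‑phenylmenthyl 14,14‑(ethylenedioxy)‑15,16‑dinorlabd‑8(17)‑en‑19‑oate, via N‑boryl sulfonohydrazide 17 (not isolated), via diazene 18 (not isolated)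
Conditions: catecholborane (2.5 equiv), CHCl3, 0 °C → rt; then NaOAc·3H2O, reflux
Reagents that add atoms: none
Why: In the Kabalka deoxygenation the C=N bond is hydroborated, acetate then induces loss of sulfinate, and the diazene loses N2 to give the C3 methylene under nearly neutral conditions that spare the alkene, ester and acetal.

**Step 9**
Reactants: 19
Product: 20 8‑phenylmenthyl 14,14‑(ethylenedioxy)‑7α‑hydroxy‑15,16‑dinorlabd‑8(17)‑en‑19‑oate
Conditions: SeO2 (0.5 equiv), t‑BuOOH (2 equiv), CH2Cl2, rt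
Reagents that add atoms: selenium dioxide, O=[Se]=O (oxygen carrier); tert‑butyl hydroperoxide, CC(C)(C)OO
Why: In the SeO2 allylic hydroxylation the ene reaction at C17 should remove the axial 7α hydrogen and the [2,3]‑shift should return the 8(17)‑alkene, placing the hydroxyl axial (α) at C7 on the face away from the C10 methyl; the tertiary C9–H is more hindered.

**Step 10**
Reactants: 20
Product: 21 8‑phenylmenthyl 7α‑hydroxy‑14‑oxo‑15,16‑dinorlabd‑8(17)‑en‑19‑oate
Conditions: p‑TsOH·H2O (0.1 equiv), acetone/H2O (10:1), rt → 40 °C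
Reagents that add atoms: water, O
Why: Mild acid‑catalysed hydrolysis of the dioxolane should release the aldehyde, which is too far from the 7‑hydroxyl to form a lactol.

**Step 11**
Reactants: 21
Product: 22 8‑phenylmenthyl 7α‑hydroxy‑14‑oxo‑15‑norlabda‑8(17),13(16)‑dien‑19‑oate
Conditions: aq. formaldehyde (37%, 1.2 equiv), pyrrolidine (0.1 equiv), propionic acid (0.1 equiv), i‑PrOH, 45 °C
Reagents that add atoms: formaldehyde, C=O
Why: Amine‑catalysed Mannich condensation and elimination (α‑methylenation of an aldehyde) installs C16 on C13 and tolerates the free hydroxyl.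

**Step 12**
Reactants: 22
Product: 23 8‑phenylmenthyl 7α‑hydroxylabda‑8(17),13(16),14‑trien‑19‑oate
Conditions: Ph3PCH3Br (3 equiv), KOt‑Bu (2.9 equiv), THF, 0 °C; then 22, 0 °C → rt
Reagents that add atoms: methyltriphenylphosphonium bromide, C[P+](c1ccccc1)(c1ccccc1)c1ccccc1.[Br-]
Why: Wittig methylenation of the enal carbonyl should give the 2‑substituted 1,3‑diene; excess ylide covers the free hydroxyl and the hindered ester is inert.

**Step 13**
Reactants: 23
Product: 24 8‑phenylmenthyl 8α,17‑epoxy‑7α‑hydroxylabda‑13(16),14‑dien‑19‑oate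
Conditions: VO(acac)2 (0.05 equiv), t‑BuOOH (1.5 equiv, in decane), CH2Cl2, 0 °C → rt
Reagents that add atoms: tert‑butyl hydroperoxide, CC(C)(C)OO
Why: The vanadium‑catalysed hydroxyl‑directed epoxidation should react only at the allylic alcohol alkene and deliver oxygen syn to the 7α‑hydroxyl, which is also the face away from the C10 methyl, so the C8–O bond is α.

**Step 14**
Reactants: 24
Product: 25 labda‑13(16),14‑diene‑7α,8α,19‑triol
Conditions: LiAlH4 (6 equiv), THF, 0 °C → reflux; aqueous NaOH work‑up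
Reagents that add atoms: none
Why: Hydride should open the epoxide by SN2 attack at the primary C17, leaving the C8–O bond (8α tertiary alcohol, 8β methyl), and should reduce the neopentyl ester to the C19 carbinol with release of the auxiliary; the isolated diene is inert.

**Step 15**
Reactants: 25; 26 (E)‑4‑acetoxycinnamic acid
Product: 27 19‑O‑[(E)‑4‑acetoxycinnamoyl]labda‑13(16),14‑diene‑7α,8α,19‑triol
Conditions: 26 (1.3 equiv), EDC·HCl (1.5 equiv), DMAP (0.2 equiv), CH2Cl2, 0 °C → rt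
Reagents that add atoms: none
Why: In the Steglich esterification the primary C19 hydroxyl should react in preference to the hindered axial secondary 7α‑hydroxyl and the tertiary 8α‑hydroxyl.

**Step 16**
Reactants: 27
Product: 28 target, 19‑O‑[(E)‑4‑hydroxycinnamoyl]labda‑13(16),14‑diene‑7α,8α,19‑triol
Conditions: K2CO3 (0.3 equiv), MeOH, 0 °C; aq. NH4Cl
Reagents that add atoms: none
Why: Base‑catalysed methanolysis should cleave the aryl acetate much faster than the hindered alkyl cinnamate and touches no stereocentre.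

**Compound list**
1 | geranyl bromide, (2E)‑1‑bromo‑3,7‑dimethylocta‑2,6‑diene | CC(C)=CCC/C(C)=C/CBr | starting material
2 | 2‑(2‑bromoethyl)‑1,3‑dioxolane | BrCCC1OCCO1 | starting material
3 | [2‑(1,3‑dioxolan‑2‑yl)ethyl]magnesium bromide | Br[Mg]CCC1OCCO1 | intermediate
4 | 2‑[(4E)‑5,9‑dimethyldeca‑4,8‑dien‑1‑yl]‑1,3‑dioxolane | CC(C)=CCC/C(C)=C/CCCC1OCCO1 | intermediate
5 | (2E,6E)‑10‑(1,3‑dioxolan‑2‑yl)‑2,6‑dimethyldeca‑2,6‑dien‑1‑ol | OC/C(C)=C/CC/C(C)=C/CCCC1OCCO1 | intermediate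
6 | 2‑[(4E,8E)‑10‑bromo‑5,9‑dimethyldeca‑4,8‑dien‑1‑yl]‑1,3‑dioxolane | BrC/C(C)=C/CC/C(C)=C/CCCC1OCCO1 | intermediate
7 | (−)‑8‑phenylmenthol, (1R,2S,5R)‑5‑methyl‑2‑(2‑phenylpropan‑2‑yl)cyclohexan‑1‑ol | CC(C)(c1ccccc1)[C@@H]1CC[C@@H](C)C[C@H]1O | starting material
8 | ethyl 2‑methyl‑3‑oxobutanoate (racemic) | CCOC(=O)C(C)C(C)=O | starting material
9 | 8‑phenylmenthyl 2‑methyl‑3‑oxobutanoate | CC(=O)C(C)C(=O)O[C@@H]1C[C@H](C)CC[C@H]1C(C)(C)c1ccccc1 | intermediate
10 | dilithium dianion of 9 | [Li+].[Li+].[CH2-]C(=O)[C-](C)C(=O)O[C@@H]1C[C@H](C)CC[C@H]1C(C)(C)c1ccccc1 | intermediate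
11 | 8‑phenylmenthyl (6E,10E)‑14‑(1,3‑dioxolan‑2‑yl)‑2,6,10‑trimethyl‑3‑oxotetradeca‑6,10‑dienoate | CC(C(=O)O[C@@H]1C[C@H](C)CC[C@H]1C(C)(C)c1ccccc1)C(=O)CC/C(C)=C/CC/C(C)=C/CCCC1OCCO1 | intermediate
12 | C4 (α‑keto ester) radical of 11 | C[C](C(=O)O[C@@H]1C[C@H](C)CC[C@H]1C(C)(C)c1ccccc1)C(=O)CC/C(C)=C/CC/C(C)=C/CCCC1OCCO1 | intermediate
13 | monocyclic (ring A) C10 radical | O5CCOC5CCC/C=C(\C)CC[C@H]2[C@@](C)(C(=O)O[C@@H]3C[C@H](C)CC[C@H]3C(C)(C)c4ccccc4)C(=O)CC[C]2C | intermediate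
14 | bicyclic C8 radical | O5CCOC5CCC[C@H]1[C](C)CC[C@H]2[C@@](C)(C(=O)O[C@@H]3C[C@H](C)CC[C@H]3C(C)(C)c4ccccc4)C(=O)CC[C@@]21C | intermediate
15 | 8‑phenylmenthyl 14,14‑(ethylenedioxy)‑3‑oxo‑15,16‑dinorlabd‑8(17)‑en‑19‑oate | O5CCOC5CCC[C@H]1C(=C)CC[C@H]2[C@@](C)(C(=O)O[C@@H]3C[C@H](C)CC[C@H]3C(C)(C)c4ccccc4)C(=O)CC[C@@]21C | intermediate
16 | C3 tosylhydrazone of 15 | O5CCOC5CCC[C@H]1C(=C)CC[C@H]2[C@@](C)(C(=O)O[C@@H]3C[C@H](C)CC[C@H]3C(C)(C)c4ccccc4)C(=NNS(=O)(=O)c6ccc(C)cc6)CC[C@@]21C | intermediate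
17 | N‑(catecholboryl) sulfonohydrazide at C3 | O5CCOC5CCC[C@H]1C(=C)CC[C@H]2[C@@](C)(C(=O)O[C@@H]3C[C@H](C)CC[C@H]3C(C)(C)c4ccccc4)C(N(B6Oc7ccccc7O6)NS(=O)(=O)c8ccc(C)cc8)CC[C@@]21C | intermediate
18 | C3 diazene | O5CCOC5CCC[C@H]1C(=C)CC[C@H]2[C@@](C)(C(=O)O[C@@H]3C[C@H](C)CC[C@H]3C(C)(C)c4ccccc4)C(N=N)CC[C@@]21C | intermediate
19 | 8‑phenylmenthyl 14,14‑(ethylenedioxy)‑15,16‑dinorlabd‑8(17)‑en‑19‑oate | O5CCOC5CCC[C@H]1C(=C)CC[C@H]2[C@@](C)(C(=O)O[C@@H]3C[C@H](C)CC[C@H]3C(C)(C)c4ccccc4)CCC[C@@]21C | intermediate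
20 | 8‑phenylmenthyl 14,14‑(ethylenedioxy)‑7α‑hydroxy‑15,16‑dinorlabd‑8(17)‑en‑19‑oate | O5CCOC5CCC[C@H]1C(=C)[C@H](O)C[C@H]2[C@@](C)(C(=O)O[C@@H]3C[C@H](C)CC[C@H]3C(C)(C)c4ccccc4)CCC[C@@]21C | intermediate
21 | 8‑phenylmenthyl 7α‑hydroxy‑14‑oxo‑15,16‑dinorlabd‑8(17)‑en‑19‑oate | O=CCCC[C@H]1C(=C)[C@H](O)C[C@H]2[C@@](C)(C(=O)O[C@@H]3C[C@H](C)CC[C@H]3C(C)(C)c4ccccc4)CCC[C@@]21C | intermediate
22 | 8‑phenylmenthyl 7α‑hydroxy‑14‑oxo‑15‑norlabda‑8(17),13(16)‑dien‑19‑oate | O=CC(=C)CC[C@H]1C(=C)[C@H](O)C[C@H]2[C@@](C)(C(=O)O[C@@H]3C[C@H](C)CC[C@H]3C(C)(C)c4ccccc4)CCC[C@@]21C | intermediate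
23 | 8‑phenylmenthyl 7α‑hydroxylabda‑8(17),13(16),14‑trien‑19‑oate | C=CC(=C)CC[C@H]1C(=C)[C@H](O)C[C@H]2[C@@](C)(C(=O)O[C@@H]3C[C@H](C)CC[C@H]3C(C)(C)c4ccccc4)CCC[C@@]21C | intermediate
24 | 8‑phenylmenthyl 8α,17‑epoxy‑7α‑hydroxylabda‑13(16),14‑dien‑19‑oate | C=CC(=C)CC[C@H]1[C@]5(OC5)[C@H](O)C[C@H]2[C@@](C)(C(=O)O[C@@H]3C[C@H](C)CC[C@H]3C(C)(C)c4ccccc4)CCC[C@@]21C | intermediate
25 | labda‑13(16),14‑diene‑7α,8α,19‑triol | C=CC(=C)CC[C@H]1[C@](C)(O)[C@H](O)C[C@H]2[C@@](C)(CO)CCC[C@@]21C | intermediate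
26 | (E)‑4‑acetoxycinnamic acid | CC(=O)Oc1ccc(/C=C/C(=O)O)cc1 | starting material
27 | 19‑O‑[(E)‑4‑acetoxycinnamoyl]labda‑13(16),14‑diene‑7α,8α,19‑triol | C=CC(=C)CC[C@H]1[C@](C)(O)[C@H](O)C[C@H]2[C@@](C)(COC(=O)/C=C/c3ccc(OC(C)=O)cc3)CCC[C@@]21C | intermediate
28 | 19‑O‑[(E)‑4‑hydroxycinnamoyl]labda‑13(16),14‑diene‑7α,8α,19‑triol (CNP0254560.2) | C=CC(=C)CC[C@H]1[C@](C)(O)[C@H](O)C[C@H]2[C@@](C)(COC(=O)/C=C/c3ccc(O)cc3)CCC[C@@]21C | target

**Step count and risks**
Total step count: 16. Longest linear sequence: 15 steps (steps 1, 2, 3 and 5 to 16, from geranyl bromide).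

Steps most likely to fail:

Step 6. The auxiliary may discriminate the faces poorly when the fully substituted C4 radical attacks C5, and the monocyclic radical may be oxidised by copper before ring B closes. The fallback sets out from bromide 6 and (+)‑8‑phenylmenthol F8 (from (S)‑pulegone) and comes back at 25; it makes the quaternary C4 centre by enolate alkylation and not in the radical step. Alcohol F8 is acylated with 2,2,6‑trimethyl‑4H‑1,3‑dioxin‑4‑one (xylene, 140 °C) to (+)‑8‑phenylmenthyl 3‑oxobutanoate F1. Its dianion (LDA, THF, 0 °C) is alkylated with 6 to the α‑unsubstituted polyene keto ester F2. Oxidative cyclization with Mn(OAc)3·2H2O, Cu(OAc)2·H2O and Yb(OTf)3 in CF3CH2OH at 0 °C, the variant with the closest precedent for high auxiliary control, should give the bicyclic β‑keto ester F3, which still has a hydrogen at C4. Methylation of its enolate (K2CO3, MeI, acetone) from the α‑face, anti to the axial C10 methyl, should then give F9, the (+)‑8‑phenylmenthyl analogue of 15, which is carried through steps 7 to 14 to give 25.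

Step 9. Hydrogen abstraction may occur at C9 and not at C7, the allylic alcohol may be over‑oxidised to the enone, or the allylic system may transpose. The fallback sets out from 19 and comes back at 20. Hydrogen‑atom‑transfer isomerisation (Co(salen)Cl and PhSiH3, both catalytic, benzene, rt) moves the exocyclic alkene into the ring to give the 7‑ene ester F4. Epoxidation with mCPBA (NaHCO3, CH2Cl2, 0 °C) from the less hindered α‑face gives the 7α,8α‑epoxide F5. Isomerisation of the epoxide to the allylic alcohol with diethylaluminium 2,2,6,6‑tetramethylpiperidide (toluene, 0 °C), which removes a proton from the C17 methyl, gives 20 with the 7α‑hydroxyl fixed by the epoxide.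

Step 15. Acylation may also occur at the 7α‑hydroxyl, or at both hydroxyls, and the acetyl group may be transferred from the aryl acetate under DMAP catalysis. The fallback sets out from 25 and comes back at 27. The cis‑7,8‑diol is first tied up as the acetonide F6 (2,2‑dimethoxypropane, PPTS, CH2Cl2). The only free hydroxyl, at C19, is then acylated with 26 (EDC·HCl, DMAP) to the acetonide ester F7. The acetonide is removed with 80% aqueous AcOH at 40 °C, which leaves the aryl acetate and the diene intact, to give 27.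

**Further compounds**
F1 | step 6 | (+)‑8‑phenylmenthyl 3‑oxobutanoate | CC(=O)CC(=O)O[C@H]1C[C@@H](C)CC[C@@H]1C(C)(C)c1ccccc1
F2 | step 6 | (+)‑8‑phenylmenthyl (6E,10E)‑14‑(1,3‑dioxolan‑2‑yl)‑6,10‑dimethyl‑3‑oxotetradeca‑6,10‑dienoate | O=C(CC(=O)CC/C(C)=C/CC/C(C)=C/CCCC1OCCO1)O[C@H]1C[C@@H](C)CC[C@@H]1C(C)(C)c1ccccc1
F3 | step 6 | (+)‑8‑phenylmenthyl 14,14‑(ethylenedioxy)‑3‑oxo‑15,16,18‑trinorlabd‑8(17)‑en‑19‑oate (C4 epimerisable) | O5CCOC5CCC[C@H]1C(=C)CC[C@H]2C(C(=O)O[C@H]3C[C@@H](C)CC[C@@H]3C(C)(C)c4ccccc4)C(=O)CC[C@@]21C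
F4 | step 9 | 8‑phenylmenthyl 14,14‑(ethylenedioxy)‑15,16‑dinorlabd‑7‑en‑19‑oate | O5CCOC5CCC[C@H]1C(C)=CC[C@H]2[C@@](C)(C(=O)O[C@@H]3C[C@H](C)CC[C@H]3C(C)(C)c4ccccc4)CCC[C@@]21C
F5 | step 9 | 8‑phenylmenthyl 7α,8α‑epoxy‑14,14‑(ethylenedioxy)‑15,16‑dinorlabdan‑19‑oate | O5CCOC5CCC[C@H]1[C@]6(C)O[C@@H]6C[C@H]2[C@@](C)(C(=O)O[C@@H]3C[C@H](C)CC[C@H]3C(C)(C)c4ccccc4)CCC[C@@]21C
F6 | step 15 | 7α,8α‑O‑isopropylidene‑labda‑13(16),14‑diene‑7α,8α,19‑triol | C=CC(=C)CC[C@H]1[C@]6(C)OC(C)(C)O[C@@H]6C[C@H]2[C@@](C)(CO)CCC[C@@]21C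
F7 | step 15 | 19‑O‑[(E)‑4‑acetoxycinnamoyl]‑7α,8α‑O‑isopropylidene‑labda‑13(16),14‑diene‑7α,8α,19‑triol | C=CC(=C)CC[C@H]1[C@]6(C)OC(C)(C)O[C@@H]6C[C@H]2[C@@](C)(COC(=O)/C=C/c3ccc(OC(C)=O)cc3)CCC[C@@]21C
F8 | step 6 | (+)‑8‑phenylmenthol, (1S,2R,5S)‑5‑methyl‑2‑(2‑phenylpropan‑2‑yl)cyclohexan‑1‑ol | CC(C)(c1ccccc1)[C@H]1CC[C@H](C)C[C@@H]1O
F9 | step 6 | (+)‑8‑phenylmenthyl 14,14‑(ethylenedioxy)‑3‑oxo‑15,16‑dinorlabd‑8(17)‑en‑19‑oate | O5CCOC5CCC[C@H]1C(=C)CC[C@H]2[C@@](C)(C(=O)O[C@H]3C[C@@H](C)CC[C@@H]3C(C)(C)c4ccccc4)C(=O)CC[C@@]21C
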